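Rings are lettered A to H from the 2,4,6-trihydroxyphenoxy end. Ring A is built, not coupled: its ether carbon (C1 of ring A), flanked by the hydroxyl-bearing C2 and C6, maps onto C4 of a symmetric 3,5-dioxoheptanedioate already carrying the ring B aryloxy group. One Claisen (Dieckmann) closure forms the chain C1–C6 bond and aromatises to the phloroglucinol carboxylate, so the doubly ortho-flanked ether between rings A and B is made earlier by phenoxide alkylation at sp3 carbon. The precursor comes from base-free acylation of a bis(silyl enol ether) with methyl malonyl chloride. Rings C to H arrive as two iodinated diaryl ether blocks through CuI-catalysed etherification; BBr3 then frees the 21 hydroxyls.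

Key step: step 7

Assumption: 2,3,4-trimethoxyphenol, 4-bromo-2,6-dimethoxyphenol and 3,4,5-trimethoxyphenylboronic acid are taken as catalogue chemicals. The double-bond geometry of the silyl enol ethers is uncontrolled, is lost on acylation and is left unspecified. The target has no stereocentre.

Step 1
Reactants: 1 syringaldehyde (4-hydroxy-3,5-dimethoxybenzaldehyde)
Product: 2 4-(benzyloxy)-3,5-dimethoxybenzaldehyde
Conditions: BnBr, K2CO3, DMF, 60 °C
Reagents that add atoms: benzyl bromide, BrCc1ccccc1
Why: Williamson O-benzylation (SN2 of the phenoxide on benzyl bromide) should proceed cleanly, the aldehyde being inert to K2CO3.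

Step 2
Reactants: 2 4-(benzyloxy)-3,5-dimethoxybenzaldehyde
Product: 4 4-(benzyloxy)-3,5-dimethoxyphenol, via aryl formate 3 (not isolated)
Conditions: mCPBA, CH2Cl2, 0 °C to rt; then K2CO3 (cat.), MeOH, rt
Reagents that add atoms: meta-chloroperoxybenzoic acid, O=C(OO)c1cccc(Cl)c1
Why: Baeyer–Villiger oxidation in which the electron-rich trioxygenated aryl group migrates in preference to hydride, followed by mild transesterification of the formate, which leaves the benzyl ether intact.

Step 3
Reactants: 4 4-(benzyloxy)-3,5-dimethoxyphenol; 5 methyl 4-chloroacetoacetate (methyl 4-chloro-3-oxobutanoate)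
Product: 6 methyl 4-[4-(benzyloxy)-3,5-dimethoxyphenoxy]-3-oxobutanoate
Conditions: NaH (2.2 equiv), THF, 0 °C; then 5, 0 to 50 °C; aq. HCl work-up
Reagents that add atoms: none
Why: Williamson-type SN2 displacement of the primary chloride by the unhindered phenoxide, the second equivalent of NaH holding 5 as its C2 enolate so that it does not self-condense, which places the future ether oxygen between rings A and B on an sp3 carbon.

Step 4
Reactants: 6 methyl 4-[4-(benzyloxy)-3,5-dimethoxyphenoxy]-3-oxobutanoate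
Product: 7 methyl 4-[4-(benzyloxy)-3,5-dimethoxyphenoxy]-3-[(trimethylsilyl)oxy]but-2-enoate
Conditions: TMSCl, Et3N, toluene, rt
Reagents that add atoms: chlorotrimethylsilane, C[Si](C)(C)Cl
Why: Soft enolisation and O-silylation of the β-keto ester gives the conjugated silyl enol ether needed for a clean γ-deprotonation.

Step 5
Reactants: 7 methyl 4-[4-(benzyloxy)-3,5-dimethoxyphenoxy]-3-[(trimethylsilyl)oxy]but-2-enoate
Product: 8 4-[4-(benzyloxy)-3,5-dimethoxyphenoxy]-1-methoxy-1,3-bis[(trimethylsilyl)oxy]buta-1,3-diene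
Conditions: LiN(iPr)2, THF, −78 °C; TMSCl, −78 °C to rt
Reagents that add atoms: chlorotrimethylsilane, C[Si](C)(C)Cl
Why: Kinetic γ-deprotonation of the vinylogous ester and O-silylation of the extended enolate gives the 1,3-bis(silyloxy)diene, a neutral equivalent of the β-keto ester dianion.

Step 6
Reactants: 8 4-[4-(benzyloxy)-3,5-dimethoxyphenoxy]-1-methoxy-1,3-bis[(trimethylsilyl)oxy]buta-1,3-diene; 9 methyl malonyl chloride (methyl 3-chloro-3-oxopropanoate)
Product: 11 dimethyl 4-[4-(benzyloxy)-3,5-dimethoxyphenoxy]-3,5-dioxoheptanedioate, via silyl ketene acetal 10 (not isolated)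
Conditions: 9 (1.3 equiv), CH2Cl2, −78 °C to rt; then 1 M HCl, 0 °C
Reagents that add atoms: none
Why: Mukaiyama-type C-acylation of the bis(silyl enol ether) at its terminal, aryloxy-bearing carbon by the acid chloride with loss of TMSCl, run without base so that the acidic methylene of 9 cannot quench the nucleophile as it would a lithium dianion, after which dilute acid removes the remaining silyl group.

Step 7
Reactants: 11 dimethyl 4-[4-(benzyloxy)-3,5-dimethoxyphenoxy]-3,5-dioxoheptanedioate
Product: 12 methyl 3-[4-(benzyloxy)-3,5-dimethoxyphenoxy]-2,4,6-trihydroxybenzoate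
Conditions: Mg(OMe)2 (3 equiv), MeOH, rt to 65 °C, Ar; then cold 1 M HCl
Reagents that add atoms: none
Why: Mg(OMe)2 turns 11 into a magnesium bis(β-dicarbonyl) chelate in which the chain C6 carbanion, flanked by the C5 ketone and the C7 ester, adds to the C1 ester carbonyl; methoxide is expelled and the cyclic triketone tautomerises irreversibly to the aromatic trihydroxybenzoate (chain C4 becomes C1 of ring A, chain C3 and C5 become its C2 and C6, chain C1 becomes its C4, and the ester sits on its C5). The closest known reaction type is the Claisen (Dieckmann) cyclisation of 3,5-dioxo esters and polyketo esters to phloroglucinol carboxylates, the laboratory counterpart of polyketide ring closure. Ring A is closed in a 6-exo-trig mode, with the C5–C6 enolate double bond inside the forming ring, and only the chain C1–C6 bond is formed. No stereocentre is present in 11 or created in 12. The step needs C-acylation to beat O-acylation (pyranone formation) and retro-Claisen cleavage; magnesium chelation ties up the enol oxygens and tempers the ketones, the doubly stabilised C6 carbanion reacts at carbon, and aromatisation drains the C-acylation pathway. Because 11 is symmetric about C4, attack of C6 on C1 and of C2 on C7 give the same product, so no regiochemical question arises.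

Step 8
Reactants: 12 methyl 3-[4-(benzyloxy)-3,5-dimethoxyphenoxy]-2,4,6-trihydroxybenzoate
Product: 14 2-[4-(benzyloxy)-3,5-dimethoxyphenoxy]benzene-1,3,5-triol, via trihydroxybenzoic acid 13 (not isolated)
Conditions: 2 M NaOH (degassed), 90 °C, Ar; then HCl to pH 2, 60 °C
Reagents that add atoms: none
Why: Saponification followed by protodecarboxylation of the 2,4,6-trihydroxybenzoic acid, which loses CO2 easily through its keto tautomer (a β-keto acid), while benzyl and aryl ethers are stable and air is excluded to protect the phloroglucinol anion.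

Step 9
Reactants: 14 2-[4-(benzyloxy)-3,5-dimethoxyphenoxy]benzene-1,3,5-triol
Product: 15 2-(benzyloxy)-1,3-dimethoxy-5-(2,4,6-trimethoxyphenoxy)benzene
Conditions: Me2SO4, K2CO3, acetone, reflux
Reagents that add atoms: dimethyl sulfate, COS(=O)(=O)OC
Why: Exhaustive Williamson O-methylation with a hard electrophile and K2CO3 in acetone, conditions that favour O- over C-methylation of phloroglucinols.

Step 10
Reactants: 15 2-(benzyloxy)-1,3-dimethoxy-5-(2,4,6-trimethoxyphenoxy)benzene
Product: 16 2,6-dimethoxy-4-(2,4,6-trimethoxyphenoxy)phenol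
Conditions: H2 (1 atm), 10% Pd/C, EtOAc/MeOH, rt
Reagents that add atoms: none
Why: Hydrogenolysis of the benzyl ether unmasks the ring B phenol, para to the ether oxygen from ring A, and leaves methyl and diaryl ethers untouched.

Step 11
Reactants: 17 2,3,4-trimethoxyphenol
Product: 18 6-iodo-2,3,4-trimethoxyphenol
Conditions: I2, NaHCO3, THF/H2O, 0 °C to rt
Reagents that add atoms: iodine, II
Why: Electrophilic aromatic iodination of the phenoxide, which directs to its only free ortho position (para is blocked by OMe), placing iodine on the carbon of rings C, E and G that will carry the ether oxygen from the preceding ring.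

Step 12
Reactants: 19 4-bromo-2,6-dimethoxyphenol
Product: 20 2-(benzyloxy)-5-bromo-1,3-dimethoxybenzene
Conditions: BnBr, K2CO3, DMF, 60 °C
Reagents that add atoms: benzyl bromide, BrCc1ccccc1
Why: Williamson O-benzylation of the phenoxide (SN2), the aryl bromide being inert.

Step 13
Reactants: 20 2-(benzyloxy)-5-bromo-1,3-dimethoxybenzene
Product: 23 [4-(benzyloxy)-3,5-dimethoxyphenyl]boronic acid, via aryllithium 21 (not isolated), via lithium aryltriisopropoxyborate 22 (not isolated)
Conditions: n-BuLi, THF, −78 °C; B(OiPr)3, −78 °C to rt; 1 M HCl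
Reagents that add atoms: triisopropyl borate, CC(C)OB(OC(C)C)OC(C)C; water, O
Why: Bromine–lithium exchange, borylation of the aryllithium and acidic hydrolysis of the borate, the standard arylboronic acid synthesis, with the benzyl ether stable at low temperature.

Step 14
Reactants: 18 6-iodo-2,3,4-trimethoxyphenol; 23 [4-(benzyloxy)-3,5-dimethoxyphenyl]boronic acid
Product: 24 2-(benzyloxy)-5-(6-iodo-2,3,4-trimethoxyphenoxy)-1,3-dimethoxybenzene
Conditions: Cu(OAc)2 (1 equiv), pyridine, 4 Å MS, CH2Cl2, air, rt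
Reagents that add atoms: none
Why: Chan–Lam oxidative O-arylation (transmetalation of the boronic acid to divalent copper, then C–O reductive elimination, with air as the terminal oxidant that returns the copper salt) runs at room temperature, tolerates di-ortho-substituted phenols and leaves the aryl iodide untouched.

Step 15
Reactants: 18 6-iodo-2,3,4-trimethoxyphenol; 25 3,4,5-trimethoxyphenylboronic acid
Product: 26 1-iodo-3,4,5-trimethoxy-2-(3,4,5-trimethoxyphenoxy)benzene
Conditions: Cu(OAc)2 (1 equiv), pyridine, 4 Å MS, CH2Cl2, air, rt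
Reagents that add atoms: none
Why: Chan–Lam oxidative O-arylation as in step 14, giving the terminal block of rings G and H with the iodide preserved.

Step 16
Reactants: 16 2,6-dimethoxy-4-(2,4,6-trimethoxyphenoxy)phenol; 24 2-(benzyloxy)-5-(6-iodo-2,3,4-trimethoxyphenoxy)-1,3-dimethoxybenzene
Product: 27 1-[2,6-dimethoxy-4-(2,4,6-trimethoxyphenoxy)phenoxy]-2-[4-(benzyloxy)-3,5-dimethoxyphenoxy]-3,4,5-trimethoxybenzene (benzyl-capped tetramer A–D)
Conditions: CuI (20 mol %), picolinic acid (40 mol %), K3PO4, DMSO, 100 °C, Ar; 24 in excess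
Reagents that add atoms: none
Why: Ullmann-type C–O coupling in which the picolinate complex of monovalent copper adds oxidatively to the aryl iodide and couples with the 2,6-dimethoxyphenoxide, a ligand system suited to ortho-substituted partners.

Step 17
Reactants: 27 benzyl-capped tetramer A–D
Product: 28 2,6-dimethoxy-4-{6-[2,6-dimethoxy-4-(2,4,6-trimethoxyphenoxy)phenoxy]-2,3,4-trimethoxyphenoxy}phenol (tetramer phenol, free OH on ring D)
Conditions: H2 (1 atm), 10% Pd/C, EtOAc/MeOH, rt
Reagents that add atoms: none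
Why: Hydrogenolysis of the single benzyl ether frees the ring D phenol for the next coupling without touching methyl or diaryl ethers.

Step 18
Reactants: 28 tetramer phenol A–D; 24 2-(benzyloxy)-5-(6-iodo-2,3,4-trimethoxyphenoxy)-1,3-dimethoxybenzene
Product: 29 benzyl-capped hexamer A–F (28 arylated on its ring D hydroxyl oxygen by the 2-[4-(benzyloxy)-3,5-dimethoxyphenoxy]-3,4,5-trimethoxyphenyl group)
Conditions: CuI (20 mol %), picolinic acid (40 mol %), K3PO4, DMSO, 100 °C, Ar; 24 in excess
Reagents that add atoms: none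
Why: The same Ullmann-type C–O coupling as in step 16, between an analogous 2,6-dimethoxyphenoxide and the same aryl iodide.

Step 19
Reactants: 29 benzyl-capped hexamer A–F
Product: 30 hexamer phenol A–F (29 with a free OH on ring F in place of the benzyloxy group)
Conditions: H2 (1 atm), 10% Pd/C, EtOAc/MeOH, rt
Reagents that add atoms: none
Why: Hydrogenolysis of the benzyl ether, as in step 17.

Step 20
Reactants: 30 hexamer phenol A–F; 26 1-iodo-3,4,5-trimethoxy-2-(3,4,5-trimethoxyphenoxy)benzene
Product: 31 henicosamethyl ether of the target (permethylated octamer A–H)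
Conditions: CuI (20 mol %), picolinic acid (40 mol %), K3PO4, DMSO, 100 °C, Ar; 26 in excess
Reagents that add atoms: none
Why: Ullmann-type C–O coupling as in steps 16 and 18, forming the ether between rings F and G and completing the octamer skeleton.

Step 21
Reactants: 31 henicosamethyl ether of the target
Product: 32 CNP0206369.0 (target, free henicosaphenol)
Conditions: BBr3 (about 1.5 equiv per OMe), CH2Cl2, −78 °C to rt, Ar; then degassed H2O, 0 °C
Reagents that add atoms: none
Why: Lewis acid-mediated aryl methyl ether cleavage, in which each methoxy oxygen coordinates BBr3 and bromide removes the methyl group by SN2 while diaryl ethers are inert, followed by hydrolysis of the aryl borates.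

Compound list
1 | syringaldehyde (4-hydroxy-3,5-dimethoxybenzaldehyde) | COc1cc(C=O)cc(OC)c1O | starting material
2 | 4-(benzyloxy)-3,5-dimethoxybenzaldehyde | COc1cc(C=O)cc(OC)c1OCc1ccccc1 | intermediate
3 | 4-(benzyloxy)-3,5-dimethoxyphenyl formate (not isolated) | COc1cc(OC=O)cc(OC)c1OCc1ccccc1 | intermediate
4 | 4-(benzyloxy)-3,5-dimethoxyphenol | COc1cc(O)cc(OC)c1OCc1ccccc1 | intermediate
5 | methyl 4-chloroacetoacetate | COC(=O)CC(=O)CCl | starting material
6 | methyl 4-[4-(benzyloxy)-3,5-dimethoxyphenoxy]-3-oxobutanoate | COC(=O)CC(=O)COc1cc(OC)c(OCc2ccccc2)c(OC)c1 | intermediate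
7 | methyl 4-[4-(benzyloxy)-3,5-dimethoxyphenoxy]-3-[(trimethylsilyl)oxy]but-2-enoate (geometry unspecified) | COC(=O)C=C(O[Si](C)(C)C)COc1cc(OC)c(OCc2ccccc2)c(OC)c1 | intermediate
8 | 4-[4-(benzyloxy)-3,5-dimethoxyphenoxy]-1-methoxy-1,3-bis[(trimethylsilyl)oxy]buta-1,3-diene (geometry unspecified) | COC(O[Si](C)(C)C)=CC(O[Si](C)(C)C)=COc1cc(OC)c(OCc2ccccc2)c(OC)c1 | intermediate
9 | methyl malonyl chloride | COC(=O)CC(Cl)=O | starting material
10 | methyl 4-[4-(benzyloxy)-3,5-dimethoxyphenoxy]-7-methoxy-3,5-dioxo-7-[(trimethylsilyl)oxy]hept-6-enoate (not isolated, geometry unspecified) | COC(=O)CC(=O)C(Oc1cc(OC)c(OCc2ccccc2)c(OC)c1)C(=O)C=C(OC)O[Si](C)(C)C | intermediate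
11 | dimethyl 4-[4-(benzyloxy)-3,5-dimethoxyphenoxy]-3,5-dioxoheptanedioate | COC(=O)CC(=O)C(Oc1cc(OC)c(OCc2ccccc2)c(OC)c1)C(=O)CC(=O)OC | intermediate
12 | methyl 3-[4-(benzyloxy)-3,5-dimethoxyphenoxy]-2,4,6-trihydroxybenzoate | COC(=O)c1c(O)cc(O)c(Oc2cc(OC)c(OCc3ccccc3)c(OC)c2)c1O | intermediate
13 | 3-[4-(benzyloxy)-3,5-dimethoxyphenoxy]-2,4,6-trihydroxybenzoic acid (not isolated) | OC(=O)c1c(O)cc(O)c(Oc2cc(OC)c(OCc3ccccc3)c(OC)c2)c1O | intermediate
14 | 2-[4-(benzyloxy)-3,5-dimethoxyphenoxy]benzene-1,3,5-triol | Oc1cc(O)c(Oc2cc(OC)c(OCc3ccccc3)c(OC)c2)c(O)c1 | intermediate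
15 | 2-(benzyloxy)-1,3-dimethoxy-5-(2,4,6-trimethoxyphenoxy)benzene | COc1cc(OC)c(Oc2cc(OC)c(OCc3ccccc3)c(OC)c2)c(OC)c1 | intermediate
16 | 2,6-dimethoxy-4-(2,4,6-trimethoxyphenoxy)phenol | COc1cc(OC)c(Oc2cc(OC)c(O)c(OC)c2)c(OC)c1 | intermediate
17 | 2,3,4-trimethoxyphenol | COc1ccc(O)c(OC)c1OC | starting material
18 | 6-iodo-2,3,4-trimethoxyphenol | COc1cc(I)c(O)c(OC)c1OC | intermediate
19 | 4-bromo-2,6-dimethoxyphenol | COc1cc(Br)cc(OC)c1O | starting material
20 | 2-(benzyloxy)-5-bromo-1,3-dimethoxybenzene | COc1cc(Br)cc(OC)c1OCc1ccccc1 | intermediate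
21 | [4-(benzyloxy)-3,5-dimethoxyphenyl]lithium (not isolated) | [Li]c1cc(OC)c(OCc2ccccc2)c(OC)c1 | intermediate
22 | lithium [4-(benzyloxy)-3,5-dimethoxyphenyl]tri(propan-2-yloxy)borate (not isolated) | [Li+].CC(C)O[B-](OC(C)C)(OC(C)C)c1cc(OC)c(OCc2ccccc2)c(OC)c1 | intermediate
23 | [4-(benzyloxy)-3,5-dimethoxyphenyl]boronic acid | COc1cc(B(O)O)cc(OC)c1OCc1ccccc1 | intermediate
24 | 2-(benzyloxy)-5-(6-iodo-2,3,4-trimethoxyphenoxy)-1,3-dimethoxybenzene | COc1cc(I)c(Oc2cc(OC)c(OCc3ccccc3)c(OC)c2)c(OC)c1OC | intermediate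
25 | 3,4,5-trimethoxyphenylboronic acid | COc1cc(B(O)O)cc(OC)c1OC | starting material
26 | 1-iodo-3,4,5-trimethoxy-2-(3,4,5-trimethoxyphenoxy)benzene | COc1cc(I)c(Oc2cc(OC)c(OC)c(OC)c2)c(OC)c1OC | intermediate
27 | benzyl-capped tetramer A–D | COc1cc(OC)c(Oc2cc(OC)c(Oc3cc(OC)c(OC)c(OC)c3Oc3cc(OC)c(OCc4ccccc4)c(OC)c3)c(OC)c2)c(OC)c1 | intermediate
28 | tetramer phenol A–D (free OH on ring D) | COc1cc(OC)c(Oc2cc(OC)c(Oc3cc(OC)c(OC)c(OC)c3Oc3cc(OC)c(O)c(OC)c3)c(OC)c2)c(OC)c1 | intermediate
29 | benzyl-capped hexamer A–F | COc1cc(OC)c(Oc2cc(OC)c(Oc3cc(OC)c(OC)c(OC)c3Oc3cc(OC)c(Oc4cc(OC)c(OC)c(OC)c4Oc4cc(OC)c(OCc5ccccc5)c(OC)c4)c(OC)c3)c(OC)c2)c(OC)c1 | intermediate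
30 | hexamer phenol A–F (free OH on ring F) | COc1cc(OC)c(Oc2cc(OC)c(Oc3cc(OC)c(OC)c(OC)c3Oc3cc(OC)c(Oc4cc(OC)c(OC)c(OC)c4Oc4cc(OC)c(O)c(OC)c4)c(OC)c3)c(OC)c2)c(OC)c1 | intermediate
31 | henicosamethyl ether of the target (permethylated octamer A–H) | COc1cc(OC)c(Oc2cc(OC)c(Oc3cc(OC)c(OC)c(OC)c3Oc3cc(OC)c(Oc4cc(OC)c(OC)c(OC)c4Oc4cc(OC)c(Oc5cc(OC)c(OC)c(OC)c5Oc5cc(OC)c(OC)c(OC)c5)c(OC)c4)c(OC)c3)c(OC)c2)c(OC)c1 | intermediate
32 | CNP0206369.0 | Oc1cc(O)c(Oc2cc(O)c(Oc3cc(O)c(O)c(O)c3Oc3cc(O)c(Oc4cc(O)c(O)c(O)c4Oc4cc(O)c(Oc5cc(O)c(O)c(O)c5Oc5cc(O)c(O)c(O)c5)c(O)c4)c(O)c3)c(O)c2)c(O)c1 | target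

Total steps: 21. Longest linear sequence: 16 steps (steps 1 to 10, then 16 to 21).

Steps most likely to fail

Step 7. The closure may be diverted by O-acylation of an enol oxygen onto the ester (pyranone formation) or by methoxide-induced retro-Claisen loss of a malonyl arm before the carbanion closes. In that case ring A would be brought in preformed instead of being built. Setting out from phenol 4, Ullmann etherification with commercial 2-iodo-1,3,5-trimethoxybenzene (CuI, picolinic acid, K3PO4, DMSO, 110 °C) should give 15 directly, where the route is rejoined; 6 to 14 are bypassed. This makes no new compound (F0). Its cost is a coupling at a di-ortho-substituted, electron-rich carbon, which is why the ring construction is preferred.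

Step 20 (the largest of the three like couplings 16, 18 and 20). Oxidative addition of copper into the electron-rich, ortho-aryloxy iodide may be slow, so that hydrodeiodination of 26 and oxidation of the hindered phenoxide compete. The fallback makes the crowded ether bond between rings F and G by SNAr and adds ring H afterwards. Formylation of 5-fluoro-1,2,3-trimethoxybenzene (Cl2CHOMe, TiCl4, CH2Cl2; the two free positions are equivalent) would give 6-fluoro-2,3,4-trimethoxybenzaldehyde F1. Setting out from 30, its phenoxide would displace the fluoride of F1, activated by the ortho-formyl group (Cs2CO3, DMSO, 120 °C), to give the heptamer aldehyde F2. Baeyer–Villiger oxidation (mCPBA, CH2Cl2) would then give the heptamer formate F3, and methanolysis (K2CO3, MeOH) the heptamer phenol F4, whose free hydroxyl sits on ring G next to the new ether. Chan–Lam coupling of F4 with boronic acid 25 (Cu(OAc)2, pyridine, 4 Å MS, CH2Cl2, air) would return to the route at 31.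

Step 21. Cleavage of 21 methyl ethers may stop short, leaving partly methylated material that cannot be separated from the polar product, and the pyrogallol rings may oxidise during aqueous isolation. The fallback isolates the product as a protected derivative. Setting out from 31, the BBr3 cleavage is run as before, but the crude polyphenol is not isolated. It is peracetylated in the same flask (Ac2O, pyridine, DMAP, rt) to the henicosaacetate F5, which is stable to air and can be chromatographed free of under-demethylated material. Acid-catalysed methanolysis of F5 (AcCl in degassed MeOH, rt, Ar) and evaporation should then release 32, where the route is rejoined.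

Further compounds
F0 | step 7 | none | none
F1 | step 20 | 6-fluoro-2,3,4-trimethoxybenzaldehyde | COc1cc(F)c(C=O)c(OC)c1OC
F2 | step 20 | heptamer aldehyde A–G (30 arylated on its ring F oxygen by the 2-formyl-3,4,5-trimethoxyphenyl group) | COc1cc(OC)c(Oc2cc(OC)c(Oc3cc(OC)c(OC)c(OC)c3Oc3cc(OC)c(Oc4cc(OC)c(OC)c(OC)c4Oc4cc(OC)c(Oc5cc(OC)c(OC)c(OC)c5C=O)c(OC)c4)c(OC)c3)c(OC)c2)c(OC)c1
F3 | step 20 | heptamer formate A–G (formyloxy group on ring G) | COc1cc(OC)c(Oc2cc(OC)c(Oc3cc(OC)c(OC)c(OC)c3Oc3cc(OC)c(Oc4cc(OC)c(OC)c(OC)c4Oc4cc(OC)c(Oc5cc(OC)c(OC)c(OC)c5OC=O)c(OC)c4)c(OC)c3)c(OC)c2)c(OC)c1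
F4 | step 20 | heptamer phenol A–G (free OH on ring G) | COc1cc(OC)c(Oc2cc(OC)c(Oc3cc(OC)c(OC)c(OC)c3Oc3cc(OC)c(Oc4cc(OC)c(OC)c(OC)c4Oc4cc(OC)c(Oc5cc(OC)c(OC)c(OC)c5O)c(OC)c4)c(OC)c3)c(OC)c2)c(OC)c1
F5 | step 21 | henicosaacetate of 32 | CC(=O)Oc1cc(OC(C)=O)c(Oc2cc(OC(C)=O)c(Oc3cc(OC(C)=O)c(OC(C)=O)c(OC(C)=O)c3Oc3cc(OC(C)=O)c(Oc4cc(OC(C)=O)c(OC(C)=O)c(OC(C)=O)c4Oc4cc(OC(C)=O)c(Oc5cc(OC(C)=O)c(OC(C)=O)c(OC(C)=O)c5Oc5cc(OC(C)=O)c(OC(C)=O)c(OC(C)=O)c5)c(OC(C)=O)c4)c(OC(C)=O)c3)c(OC(C)=O)c2)c(OC(C)=O)c1
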